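Remark: the chain is numbered C1–C15 from the alkyne CH, so the ring oxygen links C6 and C12. Methyl (R)-glycidate, PhMe2Si–B(pin) and 1,3-bis(triisopropylsilyl)propyne are taken as commercial.

**Plan**
1. Late cuts: C10–OAc (acetylation), the C1–C3 enyne end (Peterson olefination of a C4 aldehyde), C13–Br (from C13–OH with inversion).
2. Ring cut: the oxocane O–C6–C7–C8–C9–C10–C11–C12 is two five-membered rings (O–C6–C7–C8–C9 and O–C9–C10–C11–C12) sharing a transannular O···C9 bond; cutting O–C12 and C9–Cl and restoring O–C9 gives a 2,5-trans oxolane with a C12,C13 epoxide.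
3. Key cut: the oxolane is cut at O–C6 and C8–C9 into a C4–C8 allylsilane and a C9–C15 α-alkoxy aldehyde; O at C6, a heteroatom at C7 and CH2-8 bonded to C9 are the pattern a [3+2] allylsilane annulation leaves (Si at C7, later OH, then Cl).
4. Forward order: aldehyde and allylsilane; annulation closes the oxolane; Si → OH → Cl at C7; Z-alkene; hydroxyl-directed epoxidation; inversion at C10; epoxide-triggered oxonium formation and chloride opening at C9 expand the oxolane to the oxocane; then Br, enyne, acetate.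
5. Stereochemistry: C6 and C7 come from the (R)-C–Si centre of the allylsilane (asymmetric conjugate silylation). C10 comes from methyl (R)-glycidate and relays to C9 (Cram chelate) and to C12/C13 (vanadium-directed syn epoxidation), then is itself inverted (Mitsunobu).
6. C9–Cl, C12–O, C7–Cl and C13–Br are each fixed by an SN2 inversion.

Key step: step 5

Step 1
Reactants: 1 methyl (2E)-penta-2,4-dienoate
Product: 2 methyl (3R)-3-[dimethyl(phenyl)silyl]pent-4-enoate
Conditions: PhMe2Si–B(pin), CuCl (cat.), chiral imidazolinium tetrafluoroborate (NHC precursor, cat.), NaOt-Bu (cat.), THF, −78 °C; MeOH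
Reagents that add atoms: (dimethylphenylsilyl)boronic acid pinacol ester, C[Si](C)(c1ccccc1)B1OC(C)(C)C(C)(C)O1
Why: Copper-catalysed enantioselective conjugate silyl addition places silicon on the β-carbon (C6), the ligand enantiomer being chosen for the (R) centre; the step needs 1,4- rather than 1,6-addition.

Step 2
Reactants: 3 methyl (2R)-oxirane-2-carboxylate; 4 but-1-yne
Product: 5 methyl (2R)-2-hydroxyhept-4-ynoate
Conditions: 4, n-BuLi, THF, −78 °C; BF3·OEt2; then 3, −78 °C; aq. NH4Cl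
Reagents that add atoms: none
Why: BF3-mediated SN2 opening of the epoxide by the lithium acetylide at the unsubstituted carbon leaves the glycidate stereocentre (C10) untouched.

Step 3
Reactants: 5 methyl (2R)-2-hydroxyhept-4-ynoate
Product: 6 methyl (2R)-2-(naphthalen-2-ylmethoxy)hept-4-ynoate
Conditions: 2-(bromomethyl)naphthalene, Ag2O, 4 Å MS, CH2Cl2, rt, dark
Reagents that add atoms: 2-(bromomethyl)naphthalene, BrCc1ccc2ccccc2c1
Why: Silver oxide-mediated Williamson etherification is non-basic, so the α-hydroxy ester should not epimerise, and the ether can later chelate and be removed oxidatively.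

Step 4
Reactants: 6 methyl (2R)-2-(naphthalen-2-ylmethoxy)hept-4-ynoate
Product: 7 (2R)-2-(naphthalen-2-ylmethoxy)hept-4-ynal
Conditions: i-Bu2AlH, CH2Cl2, −78 °C; Rochelle salt
Reagents that add atoms: none
Why: Partial reduction of an α-alkoxy ester stops at the chelated tetrahedral aluminate at −78 °C and releases the aldehyde on work-up.

Step 5
Reactants: 2 methyl (3R)-3-[dimethyl(phenyl)silyl]pent-4-enoate; 7 (2R)-2-(naphthalen-2-ylmethoxy)hept-4-ynal
Product: 8 methyl 2-[(2S,3R,5R)-3-[dimethyl(phenyl)silyl]-5-[(1R)-1-(naphthalen-2-ylmethoxy)hex-3-yn-1-yl]oxolan-2-yl]acetate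
Conditions: SnCl4, 4 Å MS, CH2Cl2, −78 °C (7 precomplexed, then 2)
Reagents that add atoms: none
Why: SnCl4 chelates the aldehyde oxygen and the C10 ether of 7; the terminal alkene carbon C8 of 2 attacks C9 anti to silicon (anti SE2′), the β-silyl cation is bridged by a suprafacial 1,2-silyl shift, and the tin-bound C9 alkoxide opens the siliranium ion at C6 anti to silicon. The closest known reaction type is the Lewis acid-promoted [3+2] annulation of α-substituted allyl(dimethylphenyl)silanes with α-alkoxy aldehydes to 3-silyl-tetrahydrofurans. The oxolane O–C6–C7–C8–C9 closes by 5-endo opening of the three-membered silyl cation (equivalently, capture of the rearranged β-silyl cation at C6). C9 is set by the Cram chelate (C9–O syn to C10–O, 9R from 10R), C6 by inversion at the former C–Si carbon of (R)-2 (6S), and C7 by the silyl shift on the face fixed by the H-eclipsed conformation of the allylsilane, which puts silicon trans to the C6 side chain (7R). The step needs ring closure to outrun loss of the silyl group (simple allylation), which the hindered secondary silyl centre, the low temperature and the intramolecular tin alkoxide should secure, and it needs aldehyde-face control that is independent of the allylsilane, which the unsubstituted C8 terminus and the rigid chelate provide.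

Step 6
Reactants: 8 methyl 2-[(2S,3R,5R)-3-[dimethyl(phenyl)silyl]-5-[(1R)-1-(naphthalen-2-ylmethoxy)hex-3-yn-1-yl]oxolan-2-yl]acetate
Product: 10 methyl 2-[(2S,3R,5R)-3-hydroxy-5-[(1R)-1-(naphthalen-2-ylmethoxy)hex-3-yn-1-yl]oxolan-2-yl]acetate, via fluorosilane 9 (not isolated)
Conditions: HBF4·OEt2, CH2Cl2, 0 °C to rt; then KF, KHCO3, 30% H2O2, THF/MeOH, rt
Reagents that add atoms: hydrogen peroxide, OO
Why: Fleming–Tamao oxidation (ipso-protodesilylation of phenyl, then peroxide-induced migration of C7 from silicon to oxygen) replaces silicon by hydroxyl with retention, keeping C7–O trans to the C6 side chain.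

Step 7
Reactants: 10 methyl 2-[(2S,3R,5R)-3-hydroxy-5-[(1R)-1-(naphthalen-2-ylmethoxy)hex-3-yn-1-yl]oxolan-2-yl]acetate
Product: 11 methyl 2-[(2S,3S,5R)-3-chloro-5-[(1R)-1-(naphthalen-2-ylmethoxy)hex-3-yn-1-yl]oxolan-2-yl]acetate
Conditions: PPh3, CCl4, pyridine (cat.), toluene, 65 °C
Reagents that add atoms: carbon tetrachloride, ClC(Cl)(Cl)Cl
Why: Appel reaction: chloride displaces the oxyphosphonium group by SN2 with inversion, giving C7–Cl cis to the C6 side chain (7S).

Step 8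
Reactants: 11 methyl 2-[(2S,3S,5R)-3-chloro-5-[(1R)-1-(naphthalen-2-ylmethoxy)hex-3-yn-1-yl]oxolan-2-yl]acetate
Product: 12 methyl 2-[(2S,3S,5R)-3-chloro-5-[(1R,3Z)-1-(naphthalen-2-ylmethoxy)hex-3-en-1-yl]oxolan-2-yl]acetate
Conditions: H2 (1 atm), Pd/CaCO3 poisoned with Pb(OAc)2, quinoline, EtOAc, rt
Reagents that add atoms: none
Why: Lindlar semihydrogenation adds hydrogen syn to the C12–C13 alkyne to give the Z-alkene without touching the alkyl chloride or the naphthylmethyl ether.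

Step 9
Reactants: 12 methyl 2-[(2S,3S,5R)-3-chloro-5-[(1R,3Z)-1-(naphthalen-2-ylmethoxy)hex-3-en-1-yl]oxolan-2-yl]acetate
Product: 13 methyl 2-[(2S,3S,5R)-3-chloro-5-[(1R,3Z)-1-hydroxyhex-3-en-1-yl]oxolan-2-yl]acetate
Conditions: DDQ, CH2Cl2/pH 7 buffer, 0 °C to rt
Reagents that add atoms: none
Why: Oxidative cleavage of the naphthylmethyl ether by DDQ frees the C10 hydroxyl under neutral conditions that spare the isolated alkene, the chloride and the ester.

Step 10
Reactants: 13 methyl 2-[(2S,3S,5R)-3-chloro-5-[(1R,3Z)-1-hydroxyhex-3-en-1-yl]oxolan-2-yl]acetate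
Product: 14 methyl 2-[(2S,3S,5R)-3-chloro-5-[(1R)-2-[(2S,3R)-3-ethyloxiran-2-yl]-1-hydroxyethyl]oxolan-2-yl]acetate
Conditions: VO(acac)2 (cat.), t-BuOOH (in decane), CH2Cl2, 0 °C to rt
Reagents that add atoms: tert-butyl hydroperoxide, CC(C)(C)OO
Why: Hydroxyl-directed vanadium-catalysed epoxidation of a (Z)-homoallylic alcohol delivers oxygen through a chair-like vanadate with C9 and the alkene carbon C13 equatorial, giving the cis-epoxide with C12–O syn to C10–O (12S,13R).

Step 11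
Reactants: 14 methyl 2-[(2S,3S,5R)-3-chloro-5-[(1R)-2-[(2S,3R)-3-ethyloxiran-2-yl]-1-hydroxyethyl]oxolan-2-yl]acetate
Product: 15 methyl 2-[(2S,3S,5R)-3-chloro-5-[(1S)-2-[(2S,3R)-3-ethyloxiran-2-yl]-1-(4-nitrobenzoyloxy)ethyl]oxolan-2-yl]acetate
Conditions: PPh3, DIAD, 4-nitrobenzoic acid, THF, 0 °C to rt
Reagents that add atoms: 4-nitrobenzoic acid, O=C(O)c1ccc(cc1)[N+](=O)[O-]
Why: Mitsunobu reaction inverts the carbinol next to the oxolane (SN2 by the carboxylate), turning the relay centre C10 from R into the S configuration of the target.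

Step 12
Reactants: 15 methyl 2-[(2S,3S,5R)-3-chloro-5-[(1S)-2-[(2S,3R)-3-ethyloxiran-2-yl]-1-(4-nitrobenzoyloxy)ethyl]oxolan-2-yl]acetate
Product: 16 methyl 2-[(2S,3S,5R)-3-chloro-5-[(1S)-2-[(2S,3R)-3-ethyloxiran-2-yl]-1-hydroxyethyl]oxolan-2-yl]acetate
Conditions: K2CO3 (cat.), MeOH, 0 °C
Reagents that add atoms: none
Why: Base-catalysed transesterification removes the activated 4-nitrobenzoate as its methyl ester while the methyl ester, epoxide and chloride stay intact.

Step 13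
Reactants: 16 methyl 2-[(2S,3S,5R)-3-chloro-5-[(1S)-2-[(2S,3R)-3-ethyloxiran-2-yl]-1-hydroxyethyl]oxolan-2-yl]acetate
Product: 17 methyl 2-[(2S,3S,5R)-5-[(1S)-1-[(tert-butyldimethylsilyl)oxy]-2-[(2S,3R)-3-ethyloxiran-2-yl]ethyl]-3-chlorooxolan-2-yl]acetate
Conditions: TBSCl, imidazole, DMF, rt
Reagents that add atoms: tert-butyldimethylsilyl chloride, CC(C)(C)[Si](C)(C)Cl
Why: Silylation gives a C10 oxygen that cannot act as a neighbouring group at C9 in the next step, and the chlorosilane (rather than a silyl triflate) leaves the epoxide alone.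

Step 14
Reactants: 17 methyl 2-[(2S,3S,5R)-5-[(1S)-1-[(tert-butyldimethylsilyl)oxy]-2-[(2S,3R)-3-ethyloxiran-2-yl]ethyl]-3-chlorooxolan-2-yl]acetate
Product: 20 methyl 2-[(2S,3S,5S,6S,8R)-6-[(tert-butyldimethylsilyl)oxy]-3,5-dichloro-8-[(1R)-1-hydroxypropyl]oxocan-2-yl]acetate, via oxonium triflate 18 (not isolated), via triethylsilyl ether 19 (not isolated)
Conditions: TESOTf, 2,6-di-tert-butyl-4-methylpyridine, CH2Cl2, −78 °C; then n-Bu4NCl, −78 to −20 °C; then PPTS, MeOH, 0 °C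
Reagents that add atoms: tetrabutylammonium chloride, CCCC[N+](CCCC)(CCCC)CCCC.[Cl-]
Why: Ether-oxygen participation and oxonium fragmentation (a three-atom ring expansion): silylation of the epoxide lets the oxolane oxygen open it at C12 in the 5-exo mode with inversion, a stereospecific entry to the cis-fused oxonium ion, and chloride should then open C9 with inversion because C6 is flanked by the C7 chloride and the ester-bearing CH2 while C12 is flanked by the branched, silyloxylated C13.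

Step 15
Reactants: 20 methyl 2-[(2S,3S,5S,6S,8R)-6-[(tert-butyldimethylsilyl)oxy]-3,5-dichloro-8-[(1R)-1-hydroxypropyl]oxocan-2-yl]acetate
Product: 21 methyl 2-[(2S,3S,5S,6S,8R)-8-[(1S)-1-bromopropyl]-6-[(tert-butyldimethylsilyl)oxy]-3,5-dichlorooxocan-2-yl]acetate
Conditions: CBr4, P(n-C8H17)3, toluene, 70 °C
Reagents that add atoms: carbon tetrabromide, BrC(Br)(Br)Br
Why: Appel-type bromination displaces the C13 oxyphosphonium group by bromide with inversion, giving the 13S bromide anti to the C12 ether oxygen.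

Step 16
Reactants: 21 methyl 2-[(2S,3S,5S,6S,8R)-8-[(1S)-1-bromopropyl]-6-[(tert-butyldimethylsilyl)oxy]-3,5-dichlorooxocan-2-yl]acetate
Product: 22 2-[(2S,3S,5S,6S,8R)-8-[(1S)-1-bromopropyl]-6-[(tert-butyldimethylsilyl)oxy]-3,5-dichlorooxocan-2-yl]acetaldehyde
Conditions: i-Bu2AlH, CH2Cl2, −78 °C; Rochelle salt
Reagents that add atoms: none
Why: Partial reduction of the ester at −78 °C gives the C4 aldehyde; the alkyl halides and the silyl ether are inert to the hydride at this temperature.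

Step 17
Reactants: 22 2-[(2S,3S,5S,6S,8R)-8-[(1S)-1-bromopropyl]-6-[(tert-butyldimethylsilyl)oxy]-3,5-dichlorooxocan-2-yl]acetaldehyde
Product: 23 (2S,3S,5S,6S,8R)-8-[(1S)-1-bromopropyl]-6-[(tert-butyldimethylsilyl)oxy]-3,5-dichloro-2-[(2Z)-5-[tri(propan-2-yl)silyl]pent-2-en-4-yn-1-yl]oxocane
Conditions: 1,3-bis(triisopropylsilyl)propyne, n-BuLi, THF, −78 °C; then 22, −78 °C; aq. NH4Cl
Reagents that add atoms: 1,3-bis(triisopropylsilyl)prop-1-yne, CC(C)[Si](CC#C[Si](C(C)C)(C(C)C)C(C)C)(C(C)C)C(C)C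
Why: Peterson olefination with the lithiated bis-silylpropyne adds C1–C3, and syn-elimination of the bulky β-oxidosilane should favour the (Z)-enyne.

Step 18
Reactants: 23 (2S,3S,5S,6S,8R)-8-[(1S)-1-bromopropyl]-6-[(tert-butyldimethylsilyl)oxy]-3,5-dichloro-2-[(2Z)-5-[tri(propan-2-yl)silyl]pent-2-en-4-yn-1-yl]oxocane
Product: 24 (2R,4S,5S,7S,8S)-2-[(1S)-1-bromopropyl]-5,7-dichloro-8-[(2Z)-pent-2-en-4-yn-1-yl]oxocan-4-ol
Conditions: n-Bu4NF, THF, 0 °C to rt
Reagents that add atoms: none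
Why: Fluoride-mediated desilylation cleaves both the alkynyl C–Si bond and the C10 silyl ether in one operation.

Step 19
Reactants: 24 (2R,4S,5S,7S,8S)-2-[(1S)-1-bromopropyl]-5,7-dichloro-8-[(2Z)-pent-2-en-4-yn-1-yl]oxocan-4-ol
Product: 25 (2R,4S,5S,7S,8S)-2-[(1S)-1-bromopropyl]-5,7-dichloro-8-[(2Z)-pent-2-en-4-yn-1-yl]oxocan-4-yl acetate
Conditions: Ac2O, pyridine, DMAP (cat.), CH2Cl2, rt
Reagents that add atoms: acetic anhydride, CC(=O)OC(C)=O
Why: DMAP-catalysed acylation of the C10 alcohol proceeds with retention and gives the target.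

**Compound list**
1 | methyl (2E)-penta-2,4-dienoate | C=C/C=C/C(=O)OC | starting material
2 | methyl (3R)-3-[dimethyl(phenyl)silyl]pent-4-enoate | C=C[C@@H](CC(=O)OC)[Si](C)(C)c1ccccc1 | intermediate
3 | methyl (2R)-oxirane-2-carboxylate | COC(=O)[C@H]1CO1 | starting material
4 | but-1-yne | CCC#C | starting material
5 | methyl (2R)-2-hydroxyhept-4-ynoate | COC(=O)[C@H](O)CC#CCC | intermediate
6 | methyl (2R)-2-(naphthalen-2-ylmethoxy)hept-4-ynoate | COC(=O)[C@H](OCc1ccc2ccccc2c1)CC#CCC | intermediate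
7 | (2R)-2-(naphthalen-2-ylmethoxy)hept-4-ynal | O=C[C@H](OCc1ccc2ccccc2c1)CC#CCC | intermediate
8 | methyl 2-[(2S,3R,5R)-3-[dimethyl(phenyl)silyl]-5-[(1R)-1-(naphthalen-2-ylmethoxy)hex-3-yn-1-yl]oxolan-2-yl]acetate | COC(=O)C[C@@H]1O[C@@H]([C@H](OCc2ccc3ccccc3c2)CC#CCC)C[C@H]1[Si](C)(C)c4ccccc4 | intermediate
9 | methyl 2-[(2S,3R,5R)-3-[fluoro(dimethyl)silyl]-5-[(1R)-1-(naphthalen-2-ylmethoxy)hex-3-yn-1-yl]oxolan-2-yl]acetate | COC(=O)C[C@@H]1O[C@@H]([C@H](OCc2ccc3ccccc3c2)CC#CCC)C[C@H]1[Si](C)(C)F | intermediate (not isolated)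
10 | methyl 2-[(2S,3R,5R)-3-hydroxy-5-[(1R)-1-(naphthalen-2-ylmethoxy)hex-3-yn-1-yl]oxolan-2-yl]acetate | COC(=O)C[C@@H]1O[C@@H]([C@H](OCc2ccc3ccccc3c2)CC#CCC)C[C@H]1O | intermediate
11 | methyl 2-[(2S,3S,5R)-3-chloro-5-[(1R)-1-(naphthalen-2-ylmethoxy)hex-3-yn-1-yl]oxolan-2-yl]acetate | COC(=O)C[C@@H]1O[C@@H]([C@H](OCc2ccc3ccccc3c2)CC#CCC)C[C@@H]1Cl | intermediate
12 | methyl 2-[(2S,3S,5R)-3-chloro-5-[(1R,3Z)-1-(naphthalen-2-ylmethoxy)hex-3-en-1-yl]oxolan-2-yl]acetate | COC(=O)C[C@@H]1O[C@@H]([C@H](OCc2ccc3ccccc3c2)C/C=C\CC)C[C@@H]1Cl | intermediate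
13 | methyl 2-[(2S,3S,5R)-3-chloro-5-[(1R,3Z)-1-hydroxyhex-3-en-1-yl]oxolan-2-yl]acetate | COC(=O)C[C@@H]1O[C@@H]([C@H](O)C/C=C\CC)C[C@@H]1Cl | intermediate
14 | methyl 2-[(2S,3S,5R)-3-chloro-5-[(1R)-2-[(2S,3R)-3-ethyloxiran-2-yl]-1-hydroxyethyl]oxolan-2-yl]acetate | COC(=O)C[C@@H]1O[C@@H]([C@H](O)C[C@@H]2O[C@@H]2CC)C[C@@H]1Cl | intermediate
15 | methyl 2-[(2S,3S,5R)-3-chloro-5-[(1S)-2-[(2S,3R)-3-ethyloxiran-2-yl]-1-(4-nitrobenzoyloxy)ethyl]oxolan-2-yl]acetate | COC(=O)C[C@@H]1O[C@@H]([C@@H](OC(=O)c2ccc(cc2)[N+](=O)[O-])C[C@@H]3O[C@@H]3CC)C[C@@H]1Cl | intermediate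
16 | methyl 2-[(2S,3S,5R)-3-chloro-5-[(1S)-2-[(2S,3R)-3-ethyloxiran-2-yl]-1-hydroxyethyl]oxolan-2-yl]acetate | COC(=O)C[C@@H]1O[C@@H]([C@@H](O)C[C@@H]2O[C@@H]2CC)C[C@@H]1Cl | intermediate
17 | methyl 2-[(2S,3S,5R)-5-[(1S)-1-[(tert-butyldimethylsilyl)oxy]-2-[(2S,3R)-3-ethyloxiran-2-yl]ethyl]-3-chlorooxolan-2-yl]acetate | COC(=O)C[C@@H]1O[C@@H]([C@@H](O[Si](C)(C)C(C)(C)C)C[C@@H]2O[C@@H]2CC)C[C@@H]1Cl | intermediate
18 | cis-fused 1-oxoniabicyclo[3.3.0]octane triflate with O+ bonded to C6, C9 and C12 (6S,7S,9R,10S,12R,13R; C7–Cl, C10–OTBS, C13–OSiEt3, C6–CH2CO2Me) | COC(=O)C[C@@H]1[O+]2[C@@H]([C@H](O[Si](CC)(CC)CC)CC)C[C@H](O[Si](C)(C)C(C)(C)C)[C@H]2C[C@@H]1Cl.[O-]S(=O)(=O)C(F)(F)F | intermediate (not isolated)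
19 | methyl 2-[(2S,3S,5S,6S,8R)-6-[(tert-butyldimethylsilyl)oxy]-3,5-dichloro-8-[(1R)-1-[(triethylsilyl)oxy]propyl]oxocan-2-yl]acetate | COC(=O)C[C@@H]1O[C@@H]([C@H](O[Si](CC)(CC)CC)CC)C[C@H](O[Si](C)(C)C(C)(C)C)[C@@H](Cl)C[C@@H]1Cl | intermediate (not isolated)
20 | methyl 2-[(2S,3S,5S,6S,8R)-6-[(tert-butyldimethylsilyl)oxy]-3,5-dichloro-8-[(1R)-1-hydroxypropyl]oxocan-2-yl]acetate | COC(=O)C[C@@H]1O[C@@H]([C@H](O)CC)C[C@H](O[Si](C)(C)C(C)(C)C)[C@@H](Cl)C[C@@H]1Cl | intermediate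
21 | methyl 2-[(2S,3S,5S,6S,8R)-8-[(1S)-1-bromopropyl]-6-[(tert-butyldimethylsilyl)oxy]-3,5-dichlorooxocan-2-yl]acetate | COC(=O)C[C@@H]1O[C@@H]([C@@H](Br)CC)C[C@H](O[Si](C)(C)C(C)(C)C)[C@@H](Cl)C[C@@H]1Cl | intermediate
22 | 2-[(2S,3S,5S,6S,8R)-8-[(1S)-1-bromopropyl]-6-[(tert-butyldimethylsilyl)oxy]-3,5-dichlorooxocan-2-yl]acetaldehyde | O=CC[C@@H]1O[C@@H]([C@@H](Br)CC)C[C@H](O[Si](C)(C)C(C)(C)C)[C@@H](Cl)C[C@@H]1Cl | intermediate
23 | (2S,3S,5S,6S,8R)-8-[(1S)-1-bromopropyl]-6-[(tert-butyldimethylsilyl)oxy]-3,5-dichloro-2-[(2Z)-5-[tri(propan-2-yl)silyl]pent-2-en-4-yn-1-yl]oxocane | CC(C)[Si](C#C/C=C\C[C@@H]1O[C@@H]([C@@H](Br)CC)C[C@H](O[Si](C)(C)C(C)(C)C)[C@@H](Cl)C[C@@H]1Cl)(C(C)C)C(C)C | intermediate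
24 | (2R,4S,5S,7S,8S)-2-[(1S)-1-bromopropyl]-5,7-dichloro-8-[(2Z)-pent-2-en-4-yn-1-yl]oxocan-4-ol | C#C/C=C\C[C@@H]1O[C@@H]([C@@H](Br)CC)C[C@H](O)[C@@H](Cl)C[C@@H]1Cl | intermediate
25 | (2R,4S,5S,7S,8S)-2-[(1S)-1-bromopropyl]-5,7-dichloro-8-[(2Z)-pent-2-en-4-yn-1-yl]oxocan-4-yl acetate | C#C/C=C\C[C@@H]1O[C@@H]([C@@H](Br)CC)C[C@H](OC(C)=O)[C@@H](Cl)C[C@@H]1Cl | target

Total step count: 19. Longest linear sequence: 18 steps (3 to 25, steps 2 to 19).

**Steps most likely to fail**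

Step 14. The risk is the partition of chloride among the three α-carbons of the oxonium ion (opening at C6 or C12 returns oxolanes instead of the oxocane) and direct opening of the activated epoxide before the ether oxygen engages. The fallback replaces free chloride by chloride relayed from a metal held on the C10 oxygen. It sets out from alcohol 16, before silylation. The C10 titanium alkoxide is formed with ClTi(Oi-Pr)3, the epoxide is triggered with TESOTf, and n-Bu4NCl is added. The titanate anchored on O10 can pass chloride to the adjacent C9 through a five-membered arrangement, while C6 is out of its reach and C12 is reached only through a larger ring. This should give methyl 2-[(2S,3S,5S,6S,8R)-3,5-dichloro-6-hydroxy-8-[(1R)-1-[(triethylsilyl)oxy]propyl]oxocan-2-yl]acetate F1. Silylation of its free C10 hydroxyl (TBSCl, imidazole) gives 19, and PPTS in MeOH returns to the route at 20.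

Step 6. The risk is acid-promoted anti-elimination of silicon and the ring oxygen (opening of the oxolane) during cleavage of the phenyl group, or incomplete C–Si oxidation. The fallback turns that ring opening into the route and avoids both the oxidation and step 7. It sets out from 8, which is opened deliberately with BF3·OEt2 to methyl (3E,6R,7R)-6-hydroxy-7-(naphthalen-2-ylmethoxy)dodec-3-en-9-ynoate F2. A 5-endo iodoetherification of this (E)-homoallylic alcohol (I2, NaHCO3, MeCN, 0 °C; anti addition, 2,5-trans closure) should give methyl 2-[(2S,3R,5R)-3-iodo-5-[(1R)-1-(naphthalen-2-ylmethoxy)hex-3-yn-1-yl]oxolan-2-yl]acetate F3. Displacement of iodide by chloride with inversion (LiCl, DMF) returns to the route at 11.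

Step 5. The risk is loss of the silyl group from the β-silyl cation before ring closure (Hosomi–Sakurai allylation instead of annulation) or erosion of chelate control. The fallback uses a bulkier silyl group that resists desilylation and is cleaved by fluoride. It sets out from 1, which under the conditions of step 1 with the (diphenylmethyl)dimethylsilyl boronic ester would give methyl (3R)-3-[(diphenylmethyl)dimethylsilyl]pent-4-enoate F4. Annulation of F4 with 7 (SnCl4, −78 °C) would give methyl 2-[(2S,3R,5R)-3-[(diphenylmethyl)dimethylsilyl]-5-[(1R)-1-(naphthalen-2-ylmethoxy)hex-3-yn-1-yl]oxolan-2-yl]acetate F5. Treatment with n-Bu4NF cleaves the diphenylmethyl group to give fluorosilane 9, and H2O2 with KHCO3 then returns to the route at 10.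

Further compounds
F1 | step 14 | methyl 2-[(2S,3S,5S,6S,8R)-3,5-dichloro-6-hydroxy-8-[(1R)-1-[(triethylsilyl)oxy]propyl]oxocan-2-yl]acetate | COC(=O)C[C@@H]1O[C@@H]([C@H](O[Si](CC)(CC)CC)CC)C[C@H](O)[C@@H](Cl)C[C@@H]1Cl
F2 | step 6 | methyl (3E,6R,7R)-6-hydroxy-7-(naphthalen-2-ylmethoxy)dodec-3-en-9-ynoate | COC(=O)C/C=C/C[C@@H](O)[C@H](OCc1ccc2ccccc2c1)CC#CCC
F3 | step 6 | methyl 2-[(2S,3R,5R)-3-iodo-5-[(1R)-1-(naphthalen-2-ylmethoxy)hex-3-yn-1-yl]oxolan-2-yl]acetate | COC(=O)C[C@@H]1O[C@@H]([C@H](OCc2ccc3ccccc3c2)CC#CCC)C[C@H]1I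
F4 | step 5 | methyl (3R)-3-[(diphenylmethyl)dimethylsilyl]pent-4-enoate | C=C[C@@H](CC(=O)OC)[Si](C)(C)C(c1ccccc1)c1ccccc1
F5 | step 5 | methyl 2-[(2S,3R,5R)-3-[(diphenylmethyl)dimethylsilyl]-5-[(1R)-1-(naphthalen-2-ylmethoxy)hex-3-yn-1-yl]oxolan-2-yl]acetate | COC(=O)C[C@@H]1O[C@@H]([C@H](OCc2ccc3ccccc3c2)CC#CCC)C[C@H]1[Si](C)(C)C(c4ccccc4)c5ccccc5
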